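**Retrosynthetic overview**

1. Ring B is closed last, by ring-closing metathesis that forms C7=C8. The two olefin arms (C6 vinyl carbinol on C5, C9 isopropenyl on C10) sit trans-diequatorial on adjacent ring-A carbons, so C7 and C8 end the six-atom chain C7–C6–C5–C10–C9–C8 and only a trans-fused six-membered ring can form.
2. The triene comes from a bridged bicyclo[3.3.1]nonene in which C8 temporarily ties C18 (on C4) to C9 (on C10). Ring A has a local mirror plane through C5 and C2 (C4 and C10 each carry an axial methyl and an equatorial one-carbon arm), so the cis-dimethyl array is taken from a meso bicycle built on 2,6-dimethylcyclohexanone.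
3. The meso 3,9-dione is desymmetrised by chiral lithium amide deprotonation and alkylation (sets C9 and the absolute sense at C4 and C10). C5 follows by equilibration of the bridge aldehyde, C6 by oxazaborolidine reduction, the (E)-enoate by alkyne carboalumination.
4. Ring order: ring A (starting ketone), then the temporary ring C4–C18–C8–C9–C10–C5 (step 1), opened at C8=C18 (step 13), then ring B (step 16).

Key step: step 16

Remark: atom labels follow labdane numbering of the target (ring A = C1–C5 and C10; ring B = C5–C10; C18 = hydroxymethyl carbon on C4; C17 = methyl on C8; C11–C16 = side chain).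
Assumption: the (S,S)-configured lithium amide is taken to remove the α-hydrogen that leads to 7 as drawn; if the sense of induction is the opposite one, its enantiomer is used in the same way.
Assumption: in step 10 the vinyl group is taken to act as the smaller carbonyl substituent next to the doubly neopentylic ring carbon C5.

**Route**

Step 1
Reactants: 1 2,6-dimethylcyclohexanone (cis/trans mixture); 2 3-chloro-2-(chloromethyl)prop-1-ene
Product: 3 (1R,5S)-1,5-dimethyl-3-methylidenebicyclo[3.3.1]nonan-9-one (meso)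
Conditions: KOtBu (2.2 equiv), THF, 0 °C, slow addition of 2, then 60 °C
Reagents that add atoms: none
Why: Two successive enolate C-alkylations by the bis-allylic chloride (α,α′-annulation) should bridge both methyl-bearing α-carbons, and because a three-carbon bridge can only span one face of the cyclohexanone the two methyl groups end up cis, giving the meso bicycle whatever the cis/trans composition of 1.

Step 2
Reactants: 3 (1R,5S)-1,5-dimethyl-3-methylidenebicyclo[3.3.1]nonan-9-one
Product: 4 (1R,5S)-1,5-dimethylbicyclo[3.3.1]nonane-3,9-dione (meso)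
Conditions: O3, CH2Cl2/MeOH, −78 °C; then Me2S, −78 to 23 °C
Reagents that add atoms: ozone [O-][O+]=O
Why: Ozonolysis of the only C=C bond with reductive work-up should give the meso dione, in which only the C3 carbonyl has α-hydrogens.

Step 3
Reactants: 5 4-(trimethylsilyl)but-3-yn-1-ol
Product: 6 4-(trimethylsilyl)but-3-yn-1-yl trifluoromethanesulfonate
Conditions: (CF3SO2)2O, pyridine, CH2Cl2, −20 °C
Reagents that add atoms: trifluoromethanesulfonic anhydride O=S(=O)(OS(=O)(=O)C(F)(F)F)C(F)(F)F
Why: O-Sulfonylation of the primary alcohol should give an electrophile reactive enough to alkylate a hindered enolate below −40 °C, where elimination to the enyne is slow.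

Step 4
Reactants: 4 (1R,5S)-1,5-dimethylbicyclo[3.3.1]nonane-3,9-dione; 6 4-(trimethylsilyl)but-3-yn-1-yl trifluoromethanesulfonate
Product: 7 (1S,2S,5R)-1,5-dimethyl-2-[4-(trimethylsilyl)but-3-yn-1-yl]bicyclo[3.3.1]nonane-3,9-dione
Conditions: LiN[(S)-CH(Me)Ph]2 (from the amine and n-BuLi), LiCl, THF, −78 °C; then 6, DMPU, −78 to −40 °C
Reagents that add atoms: none
Why: Enantiotopic-group-selective deprotonation of the meso ketone by the chiral lithium amide (the bridge carbonyl has no α-hydrogen), followed by stereoelectronically favoured axial enolate alkylation on the open face next to the one-carbon bridge, should set C9 (side chain axial) and, through the choice of the α-carbon that becomes C9, the absolute configuration at C4 and C10.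

Step 5
Reactants: 7 (1S,2S,5R)-1,5-dimethyl-2-[4-(trimethylsilyl)but-3-yn-1-yl]bicyclo[3.3.1]nonane-3,9-dione
Product: 8 1,5-dimethyl-9-oxo-4-[4-(trimethylsilyl)but-3-yn-1-yl]bicyclo[3.3.1]non-2-en-3-yl trifluoromethanesulfonate (stereocentres as in 7)
Conditions: LiN(iPr)2, THF, −78 °C; then N-(5-chloropyridin-2-yl)bis(trifluoromethanesulfonyl)imide, −78 to 0 °C
Reagents that add atoms: N-(5-chloropyridin-2-yl)bis(trifluoromethanesulfonyl)imide O=S(=O)(N(c1ccc(Cl)cn1)S(=O)(=O)C(F)(F)F)C(F)(F)F
Why: Kinetic deprotonation at the unsubstituted methylene rather than at the substituted α-carbon and O-triflation of the enolate should give the enol triflate without touching C9.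

Step 6
Reactants: 8 1,5-dimethyl-9-oxo-4-[4-(trimethylsilyl)but-3-yn-1-yl]bicyclo[3.3.1]non-2-en-3-yl trifluoromethanesulfonate
Product: 9 1,3,5-trimethyl-4-[4-(trimethylsilyl)but-3-yn-1-yl]bicyclo[3.3.1]non-2-en-9-one (stereocentres as in 7)
Conditions: Me2CuLi (from CuI and 2 MeLi), THF, −20 °C
Reagents that add atoms: lithium dimethylcuprate [Li+].C[Cu-]C
Why: Cross-coupling of the enol triflate with the cuprate should install the C17 methyl group with retention of the double bond position and so create the trisubstituted C8=C18 alkene that is cleaved in step 13.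

Step 7
Reactants: 9 1,3,5-trimethyl-4-[4-(trimethylsilyl)but-3-yn-1-yl]bicyclo[3.3.1]non-2-en-9-one
Product: 12 4-(but-3-yn-1-yl)-1,3,5-trimethylbicyclo[3.3.1]non-2-ene-9-carbaldehyde (formyl group syn to the saturated C6–C8 bridge), via methyl enol ether 10 (not isolated), via C-silylated aldehyde 11 (not isolated)
Conditions: Ph3P=CHOMe (from [Ph3PCH2OMe]Cl and KN(SiMe3)2), toluene, 0 to 80 °C; then 2 M HCl, THF, 23 °C; then K2CO3, MeOH, 23 °C
Reagents that add atoms: (methoxymethyl)triphenylphosphonium chloride COC[P+](c1ccccc1)(c1ccccc1)c1ccccc1.[Cl-]; water O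
Why: Wittig methoxymethylenation of the tied-back bridge ketone, enol ether hydrolysis and base treatment should give the one-carbon homologue in which C5 has equilibrated (thermodynamic control) to the epimer whose formyl carbon C6 lies away from the axial C9 side chain, the methanolic carbonate also removing the alkynyl silyl group.

Step 8
Reactants: 12 4-(but-3-yn-1-yl)-1,3,5-trimethylbicyclo[3.3.1]non-2-ene-9-carbaldehyde
Product: 13 1-[4-(but-3-yn-1-yl)-1,3,5-trimethylbicyclo[3.3.1]non-2-en-9-yl]prop-2-en-1-ol (both C6 epimers)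
Conditions: CH2=CHMgBr (2.5 equiv), THF, −78 to 0 °C
Reagents that add atoms: vinylmagnesium bromide C=C[Mg]Br
Why: Grignard 1,2-addition installs C7 and the sacrificial methylene; the flanking quaternary carbons C4 and C10 are too alike to bias the new carbinol centre, so both epimers are expected and C6 is reset in steps 9 and 10.

Step 9
Reactants: 13 1-[4-(but-3-yn-1-yl)-1,3,5-trimethylbicyclo[3.3.1]non-2-en-9-yl]prop-2-en-1-ol
Product: 14 1-[4-(but-3-yn-1-yl)-1,3,5-trimethylbicyclo[3.3.1]non-2-en-9-yl]prop-2-en-1-one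
Conditions: Dess–Martin periodinane, NaHCO3, CH2Cl2, 0 to 23 °C
Reagents that add atoms: none
Why: Dess–Martin oxidation should converge both carbinol epimers on one vinyl ketone under non-basic conditions that should not epimerise C5.

Step 10
Reactants: 14 1-[4-(but-3-yn-1-yl)-1,3,5-trimethylbicyclo[3.3.1]non-2-en-9-yl]prop-2-en-1-one
Product: 15 (1R)-1-[4-(but-3-yn-1-yl)-1,3,5-trimethylbicyclo[3.3.1]non-2-en-9-yl]prop-2-en-1-ol
Conditions: (S)-2-methyl-CBS-oxazaborolidine (0.5 equiv), catecholborane, toluene, −78 °C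
Reagents that add atoms: none
Why: Corey–Bakshi–Shibata reduction, with vinyl as the small and the ring carbon C5 as the large substituent, should deliver hydride to one carbonyl face under reagent control and set C6 as (R), while the terminal alkyne is inert to catecholborane at this temperature.

Step 11
Reactants: 15 (1R)-1-[4-(but-3-yn-1-yl)-1,3,5-trimethylbicyclo[3.3.1]non-2-en-9-yl]prop-2-en-1-ol
Product: 16 tert-butyldimethylsilyl ether of 15
Conditions: tBuMe2SiOSO2CF3, 2,6-lutidine, CH2Cl2, −78 to 0 °C
Reagents that add atoms: tert-butyldimethylsilyl trifluoromethanesulfonate CC(C)(C)[Si](C)(C)OS(=O)(=O)C(F)(F)F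
Why: O-Silylation with the silyl triflate should protect the hindered allylic alcohol so that it cannot open the epoxide formed in step 13.

Step 12
Reactants: 16 tert-butyldimethylsilyl ether of 15
Product: 17 methyl (2E)-5-{9-[(1R)-1-(tert-butyldimethylsilyloxy)prop-2-en-1-yl]-1,3,5-trimethylbicyclo[3.3.1]non-2-en-4-yl}-3-methylpent-2-enoate
Conditions: Me3Al (3 equiv), Cp2ZrCl2 (0.3 equiv), CH2Cl2, 0 to 23 °C; then ClCO2Me, 0 °C
Reagents that add atoms: trimethylaluminium C[Al](C)C; methyl chloroformate COC(=O)Cl
Why: Negishi carboalumination adds methyl and aluminium syn across the terminal alkyne with methyl on the internal carbon, and acylation of the alkenylalane with retention should give the (E)-3-methyl enoate as a single geometric isomer.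

Step 13
Reactants: 17 methyl (2E)-5-{9-[(1R)-1-(tert-butyldimethylsilyloxy)prop-2-en-1-yl]-1,3,5-trimethylbicyclo[3.3.1]non-2-en-4-yl}-3-methylpent-2-enoate
Product: 19 methyl (2E)-6-{2-[(1R)-1-(tert-butyldimethylsilyloxy)prop-2-en-1-yl]-3-formyl-1,3-dimethylcyclohexyl}-3-methyl-7-oxooct-2-enoate, via epoxide 18 (not isolated)
Conditions: 3-ClC6H4CO3H (1.05 equiv), NaHCO3, CH2Cl2, −10 °C; then H5IO6, THF/H2O, 0 °C
Reagents that add atoms: 3-chloroperoxybenzoic acid O=C(OO)c1cccc(Cl)c1; water O
Why: Prilezhaev epoxidation should take the electron-rich trisubstituted ring alkene in preference to the monosubstituted vinyl group and the electron-poor enoate, and periodic acid should hydrolyse and cleave the epoxide (glycol cleavage) so that the temporary ring opens to the C18 aldehyde and the C8 methyl ketone.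

Step 14
Reactants: 19 methyl (2E)-6-{2-[(1R)-1-(tert-butyldimethylsilyloxy)prop-2-en-1-yl]-3-formyl-1,3-dimethylcyclohexyl}-3-methyl-7-oxooct-2-enoate
Product: 20 methyl (2E)-6-{2-[(1R)-1-(tert-butyldimethylsilyloxy)prop-2-en-1-yl]-3-(hydroxymethyl)-1,3-dimethylcyclohexyl}-3-methyl-7-oxooct-2-enoate
Conditions: NaBH(OAc)3, AcOH (cat.), CH2Cl2, 0 to 23 °C
Reagents that add atoms: none
Why: Chemoselective hydride reduction by the acetoxyborohydride should take the aldehyde but not the methyl ketone or the enoate, under slightly acidic conditions that should spare the C9 centre next to the ketone.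

Step 15
Reactants: 20 methyl (2E)-6-{2-[(1R)-1-(tert-butyldimethylsilyloxy)prop-2-en-1-yl]-3-(hydroxymethyl)-1,3-dimethylcyclohexyl}-3-methyl-7-oxooct-2-enoate
Product: 21 methyl (2E)-6-{2-[(1R)-1-(tert-butyldimethylsilyloxy)prop-2-en-1-yl]-3-(hydroxymethyl)-1,3-dimethylcyclohexyl}-3,7-dimethylocta-2,7-dienoate
Conditions: Zn, CH2Br2, TiCl4, THF/CH2Cl2, 0 to 23 °C
Reagents that add atoms: dibromomethane BrCBr
Why: Takai–Lombardo methylenation with the non-basic geminal dizinc/titanium reagent should turn the methyl ketone into the isopropenyl group without epimerising C9 and without touching the ester.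

Step 16
Reactants: 21 methyl (2E)-6-{2-[(1R)-1-(tert-butyldimethylsilyloxy)prop-2-en-1-yl]-3-(hydroxymethyl)-1,3-dimethylcyclohexyl}-3,7-dimethylocta-2,7-dienoate
Product: 22 methyl (2E)-5-[(1R,4R,4aS,5S,8aS)-4-(tert-butyldimethylsilyloxy)-5-(hydroxymethyl)-2,5,8a-trimethyl-1,4,4a,5,6,7,8,8a-octahydronaphthalen-1-yl]-3-methylpent-2-enoate
Conditions: second-generation Hoveyda–Grubbs catalyst (5 mol %), toluene (0.005 M), 80 °C, argon sparge
Reagents that add atoms: none
Why: The ruthenium alkylidene should load on the monosubstituted C6 vinyl group to give a Ru=C7 alkylidene, which then engages the 1,1-disubstituted isopropenyl group through a ruthenacyclobutane whose cycloreversion forms C7=C8 and expels ethene. The closest known reaction type is ring-closing olefin metathesis of a 1,7-diene to a trisubstituted cyclohexene carrying an allylic silyl ether. Ring B is closed in the six-membered mode by joining the ends of the chain C7–C6–C5–C10–C9–C8, whose termini hang from the trans-diequatorial arms on the adjacent ring-A carbons C5 and C10, so the new ring is necessarily trans-fused and the bridged skeleton of 17 has become the fused decalin. No stereocentre is formed; C4, C5, C6, C9 and C10 are carried in unchanged and none is epimerisable under the neutral conditions. The step needs chemoselectivity for the vinyl/isopropenyl pair over the C13=C14 enoate and over intermolecular coupling; the electron-poor trisubstituted enoate does not metathesise, only the six-membered closure is geometrically available, and high dilution with ethene removal drives it.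

Step 17
Reactants: 22 methyl (2E)-5-[(1R,4R,4aS,5S,8aS)-4-(tert-butyldimethylsilyloxy)-5-(hydroxymethyl)-2,5,8a-trimethyl-1,4,4a,5,6,7,8,8a-octahydronaphthalen-1-yl]-3-methylpent-2-enoate
Product: 23 methyl (2E)-5-[(1R,4R,4aS,5S,8aS)-4-hydroxy-5-(hydroxymethyl)-2,5,8a-trimethyl-1,4,4a,5,6,7,8,8a-octahydronaphthalen-1-yl]-3-methylpent-2-enoate
Conditions: Bu4NF, THF, 0 to 45 °C
Reagents that add atoms: none
Why: Fluoride-mediated silyl ether cleavage should free the C6 hydroxyl without affecting the methyl ester, the alkenes or any stereocentre.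

**Compound list**

1 | 2,6-dimethylcyclohexanone (cis/trans mixture) | CC1CCCC(C)C1=O | starting material
2 | 3-chloro-2-(chloromethyl)prop-1-ene | C=C(CCl)CCl | starting material
3 | (1R,5S)-1,5-dimethyl-3-methylidenebicyclo[3.3.1]nonan-9-one (meso) | C=C1C[C@@]2(C)CCC[C@@](C)(C1)C2=O | intermediate
4 | (1R,5S)-1,5-dimethylbicyclo[3.3.1]nonane-3,9-dione (meso) | O=C1C[C@@]2(C)CCC[C@@](C)(C1)C2=O | intermediate
5 | 4-(trimethylsilyl)but-3-yn-1-ol | C[Si](C)(C)C#CCCO | starting material
6 | 4-(trimethylsilyl)but-3-yn-1-yl trifluoromethanesulfonate | C[Si](C)(C)C#CCCOS(=O)(=O)C(F)(F)F | intermediate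
7 | (1S,2S,5R)-1,5-dimethyl-2-[4-(trimethylsilyl)but-3-yn-1-yl]bicyclo[3.3.1]nonane-3,9-dione (side chain axial on the 3-oxo ring and syn to the C9 carbonyl bridge) | O=C1C[C@@]2(C)CCC[C@@](C)([C@@H]1CCC#C[Si](C)(C)C)C2=O | intermediate
8 | 1,5-dimethyl-9-oxo-4-[4-(trimethylsilyl)but-3-yn-1-yl]bicyclo[3.3.1]non-2-en-3-yl trifluoromethanesulfonate (stereocentres as in 7) | FC(F)(F)S(=O)(=O)OC1=C[C@@]2(C)CCC[C@@](C)([C@@H]1CCC#C[Si](C)(C)C)C2=O | intermediate
9 | 1,3,5-trimethyl-4-[4-(trimethylsilyl)but-3-yn-1-yl]bicyclo[3.3.1]non-2-en-9-one (stereocentres as in 7) | CC1=C[C@@]2(C)CCC[C@@](C)([C@@H]1CCC#C[Si](C)(C)C)C2=O | intermediate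
10 | 9-(methoxymethylidene)-1,3,5-trimethyl-4-[4-(trimethylsilyl)but-3-yn-1-yl]bicyclo[3.3.1]non-2-ene (both enol ether isomers) | CC1=C[C@@]2(C)CCC[C@@](C)([C@@H]1CCC#C[Si](C)(C)C)C2=COC | intermediate
11 | 1,3,5-trimethyl-4-[4-(trimethylsilyl)but-3-yn-1-yl]bicyclo[3.3.1]non-2-ene-9-carbaldehyde (formyl group syn to the saturated C6–C8 bridge) | CC1=C[C@@]2(C)CCC[C@@](C)([C@@H]1CCC#C[Si](C)(C)C)[C@@H]2C=O | intermediate
12 | 4-(but-3-yn-1-yl)-1,3,5-trimethylbicyclo[3.3.1]non-2-ene-9-carbaldehyde (formyl group syn to the saturated C6–C8 bridge) | CC1=C[C@@]2(C)CCC[C@@](C)([C@@H]1CCC#C)[C@@H]2C=O | intermediate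
13 | 1-[4-(but-3-yn-1-yl)-1,3,5-trimethylbicyclo[3.3.1]non-2-en-9-yl]prop-2-en-1-ol (both carbinol epimers) | CC1=C[C@@]2(C)CCC[C@@](C)([C@@H]1CCC#C)[C@@H]2C(O)C=C | intermediate
14 | 1-[4-(but-3-yn-1-yl)-1,3,5-trimethylbicyclo[3.3.1]non-2-en-9-yl]prop-2-en-1-one | CC1=C[C@@]2(C)CCC[C@@](C)([C@@H]1CCC#C)[C@@H]2C(=O)C=C | intermediate
15 | (1R)-1-[4-(but-3-yn-1-yl)-1,3,5-trimethylbicyclo[3.3.1]non-2-en-9-yl]prop-2-en-1-ol | CC1=C[C@@]2(C)CCC[C@@](C)([C@@H]1CCC#C)[C@@H]2[C@@H](C=C)O | intermediate
16 | tert-butyldimethylsilyl ether of 15 | CC1=C[C@@]2(C)CCC[C@@](C)([C@@H]1CCC#C)[C@@H]2[C@@H](C=C)O[Si](C)(C)C(C)(C)C | intermediate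
17 | methyl (2E)-5-{9-[(1R)-1-(tert-butyldimethylsilyloxy)prop-2-en-1-yl]-1,3,5-trimethylbicyclo[3.3.1]non-2-en-4-yl}-3-methylpent-2-enoate | CC1=C[C@@]2(C)CCC[C@@](C)([C@@H]1CC/C(C)=C/C(=O)OC)[C@@H]2[C@@H](C=C)O[Si](C)(C)C(C)(C)C | intermediate
18 | 2,3-epoxide of 17 (epoxide configuration immaterial) | CC12OC1[C@@]3(C)CCC[C@@](C)([C@@H]2CC/C(C)=C/C(=O)OC)[C@@H]3[C@@H](C=C)O[Si](C)(C)C(C)(C)C | intermediate
19 | methyl (2E)-6-{2-[(1R)-1-(tert-butyldimethylsilyloxy)prop-2-en-1-yl]-3-formyl-1,3-dimethylcyclohexyl}-3-methyl-7-oxooct-2-enoate (stereocentres as in 23) | COC(=O)/C=C(\C)CC[C@H](C(C)=O)[C@@]1(C)[C@H]([C@@H](C=C)O[Si](C)(C)C(C)(C)C)[C@@](C)(C=O)CCC1 | intermediate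
20 | methyl (2E)-6-{2-[(1R)-1-(tert-butyldimethylsilyloxy)prop-2-en-1-yl]-3-(hydroxymethyl)-1,3-dimethylcyclohexyl}-3-methyl-7-oxooct-2-enoate (stereocentres as in 23) | COC(=O)/C=C(\C)CC[C@H](C(C)=O)[C@@]1(C)[C@H]([C@@H](C=C)O[Si](C)(C)C(C)(C)C)[C@@](C)(CO)CCC1 | intermediate
21 | methyl (2E)-6-{2-[(1R)-1-(tert-butyldimethylsilyloxy)prop-2-en-1-yl]-3-(hydroxymethyl)-1,3-dimethylcyclohexyl}-3,7-dimethylocta-2,7-dienoate (stereocentres as in 23) | COC(=O)/C=C(\C)CC[C@H](C(C)=C)[C@@]1(C)[C@H]([C@@H](C=C)O[Si](C)(C)C(C)(C)C)[C@@](C)(CO)CCC1 | intermediate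
22 | methyl (2E)-5-[(1R,4R,4aS,5S,8aS)-4-(tert-butyldimethylsilyloxy)-5-(hydroxymethyl)-2,5,8a-trimethyl-1,4,4a,5,6,7,8,8a-octahydronaphthalen-1-yl]-3-methylpent-2-enoate | COC(=O)/C=C(\C)CC[C@@H]1C(C)=C[C@@H](O[Si](C)(C)C(C)(C)C)[C@@H]2[C@@](C)(CO)CCC[C@@]12C | intermediate
23 | methyl (2E)-5-[(1R,4R,4aS,5S,8aS)-4-hydroxy-5-(hydroxymethyl)-2,5,8a-trimethyl-1,4,4a,5,6,7,8,8a-octahydronaphthalen-1-yl]-3-methylpent-2-enoate | COC(=O)/C=C(\C)CC[C@@H]1C(C)=C[C@@H](O)[C@@H]2[C@@](C)(CO)CCC[C@@]12C | target

**Step count and risks**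

Total step count: 17. Longest linear sequence: 16 steps (steps 1, 2 and 4–17, from 2,6-dimethylcyclohexanone); step 3 is a one-step side branch.

Steps most likely to fail:

- **Step 4.** The risk is proton return within the amide/enolate aggregate with loss of enantiotopic discrimination, together with sluggish C-alkylation of the hindered enolate. The fallback replaces the chiral base by a bound auxiliary and sets out from 4. Condensation of the unhindered C3 carbonyl with 1-amino-2-(methoxymethyl)pyrrolidine (SAMP or RAMP, the enantiomer that leads to 7 being chosen by trial) should give the hydrazone F1. Deprotonation with LiN(iPr)2 and alkylation with 6 should give the alkylated hydrazone F2; axial attack is combined with an azaenolate face fixed by the auxiliary, so only one of the two α-carbons is a matched site. Two-phase hydrolysis with aqueous oxalic acid returns the route at 7.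

- **Step 7.** The risk is failure of the phosphorus ylide to add to the doubly neopentylic bridge carbonyl, or incomplete equilibration at C5. The fallback sets out from 9. Methylene transfer with dimethylsulfonium methylide (Me3SI, KN(SiMe3)2, THF/DMSO; Corey–Chaykovsky epoxidation), which adds to hindered ketones more readily, should give the spiro-epoxide F3. MgBr2·OEt2 should then open it with 1,2-hydride shift (Meinwald rearrangement) to the silylated aldehyde 11, where the route is rejoined; K2CO3/MeOH as in step 7 then gives 12.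

- **Step 16.** The risk is slow loading of the catalyst on the congested diene and competing oligomerisation before the hindered isopropenyl group is engaged. The fallback sets out from 20 and closes the same bond by carbonyl olefination. Silylation of the C18 hydroxyl (tBuMe2SiCl, imidazole) should give the bis-silyl keto ester F4. One equivalent of Mo(=CHCMe2Ph)(=N-2,6-iPr2C6H3)[OCMe(CF3)2]2 (benzene, 25 °C) should exchange onto the vinyl group, and the resulting Mo=C7 alkylidene should olefinate the C8 ketone intramolecularly (olefin metathesis/carbonyl olefination ring closure) to the bis-silyl ether F5. Bu4NF then returns the route at 23.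

Further compounds
F1 | step 4 | SAMP or RAMP hydrazone of 4 at the C3 carbonyl (configuration of the auxiliary not encoded in the SMILES of F1 and F2) | COCC1CCCN1N=C1C[C@@]2(C)CCC[C@@](C)(C1)C2=O
F2 | step 4 | SAMP or RAMP hydrazone of 7 | COCC1CCCN1N=C1C[C@@]2(C)CCC[C@@](C)([C@@H]1CCC#C[Si](C)(C)C)C2=O
F3 | step 7 | spiro-epoxide of 9 at the bridge carbon (9-spiro-oxirane) | CC1=C[C@@]2(C)CCC[C@@](C)([C@@H]1CCC#C[Si](C)(C)C)C23CO3
F4 | step 16 | C18 tert-butyldimethylsilyl ether of 20 | COC(=O)/C=C(\C)CC[C@H](C(C)=O)[C@@]1(C)[C@H]([C@@H](C=C)O[Si](C)(C)C(C)(C)C)[C@@](C)(CO[Si](C)(C)C(C)(C)C)CCC1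
F5 | step 16 | C18 tert-butyldimethylsilyl ether of 22 | COC(=O)/C=C(\C)CC[C@@H]1C(C)=C[C@@H](O[Si](C)(C)C(C)(C)C)[C@@H]2[C@@](C)(CO[Si](C)(C)C(C)(C)C)CCC[C@@]12C
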